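**Retrosynthetic overview**

1. Both pyran rings are opened at O1–C2 (Mitsunobu etherification with inversion), which leads back to a methylene-bridged bis[(3R)-3-hydroxy-3-phenylpropyl]arene.
2. The strategy rests on one feature: in each flavan unit the chain C4a–C4–C3–C2(Ph)–O1, attached at C4a (the aryl carbon between 5-OMe and O-8a), is 2-phenyloxetane cut at its CH2–O bond. Both C4a–C4 bonds are therefore made from one bis-aryllithium and two molecules of (R)-2-phenyloxetane.
3. The dibromide comes from ortho-lithiated 1-methoxy-3,5-bis(methoxymethoxy)benzene (ring A, C8) and a 3-bromo-2-methoxybenzaldehyde (ring B, C6) made from 2,4,6-trihydroxybenzaldehyde, followed by ionic reduction and bromination of ring A.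
4. Ring order: both benzene rings are bought; the two pyran rings are closed last, together, in step 11.

Key step: step 9

Remark: chroman numbering is used for both arenes (ring A is bridged at C8, ring B at C6); the 7-oxygens are carried as MOM ethers like the 8a-oxygens, because a chain on C4a can only close onto O-8a, O-7 being para to it.

**Route**

Step 1
Reactants: 1 5-methoxyresorcinol
Product: 2 1-methoxy-3,5-bis(methoxymethoxy)benzene
Conditions: MOMCl (2.5 equiv), i-Pr2NEt (3 equiv), CH2Cl2, 0 °C to rt
Reagents that add atoms: chloromethyl methyl ether, COCCl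
Why: Base-mediated O-alkylation of both phenols (Williamson-type acetal formation) should give the bis-MOM ether, whose two MOM groups serve as ortho-directing groups in step 5.

Step 2
Reactants: 3 2,4,6-trihydroxybenzaldehyde
Product: 4 2-hydroxy-4,6-bis(methoxymethoxy)benzaldehyde
Conditions: MOMCl (2.1 equiv), i-Pr2NEt (2.5 equiv), CH2Cl2–DMF, 0 °C to rt
Reagents that add atoms: chloromethyl methyl ether, COCCl
Why: Williamson-type O-alkylation takes the 4-hydroxyl and one ortho hydroxyl, while the last hydroxyl is held in a hydrogen bond to the formyl oxygen and stays free, the usual outcome for 2,4,6-trihydroxyaryl carbonyl compounds.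

Step 3
Reactants: 4 2-hydroxy-4,6-bis(methoxymethoxy)benzaldehyde
Product: 5 3-bromo-2-hydroxy-4,6-bis(methoxymethoxy)benzaldehyde
Conditions: NBS (1.0 equiv), CH2Cl2, 0 °C, dark
Reagents that add atoms: N-bromosuccinimide, O=C1CCC(=O)N1Br
Why: Electrophilic aromatic bromination should occur ortho to the free chelated hydroxyl (C3), as is usual for 2-hydroxy-4,6-dialkoxyaryl aldehydes and ketones, because C5 lies between two MOM ethers; this places bromine on the future C4a of ring B.

Step 4
Reactants: 5 3-bromo-2-hydroxy-4,6-bis(methoxymethoxy)benzaldehyde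
Product: 6 3-bromo-2-methoxy-4,6-bis(methoxymethoxy)benzaldehyde
Conditions: MeI (3 equiv), K2CO3, DMF, 40 °C
Reagents that add atoms: iodomethane, CI
Why: Williamson O-methylation of the hindered chelated phenoxide in DMF installs the 5-OMe of ring B between the formyl carbon (future C6) and the bromine (future C4a).

Step 5
Reactants: 2 1-methoxy-3,5-bis(methoxymethoxy)benzene; 6 3-bromo-2-methoxy-4,6-bis(methoxymethoxy)benzaldehyde
Product: 8 [3-bromo-2-methoxy-4,6-bis(methoxymethoxy)phenyl][4-methoxy-2,6-bis(methoxymethoxy)phenyl]methanol (racemic), via ring A aryllithium 7 (not isolated)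
Conditions: 2 (1.25 equiv), n-BuLi (1.15 equiv), THF, 0 °C, 1 h; then 6 (1.0 equiv), −78 to −40 °C; H2O quench; crude carbinol used directly
Reagents that add atoms: none
Why: Directed ortho-lithiation at the carbon between the two MOM ethers (the doubly activated site, favoured over the two sites between OMe and OMOM) gives aryllithium 7, whose 1,2-addition to the aldehyde at −78 °C is faster than bromine–lithium exchange, so the ring A C8–carbinol bond forms with the bromine intact; the carbinol stereocentre is racemic and is removed in step 6.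

Step 6
Reactants: 8 [3-bromo-2-methoxy-4,6-bis(methoxymethoxy)phenyl][4-methoxy-2,6-bis(methoxymethoxy)phenyl]methanol
Product: 9 2-{[3-bromo-2-methoxy-4,6-bis(methoxymethoxy)phenyl]methyl}-5-methoxy-1,3-bis(methoxymethoxy)benzene
Conditions: Et3SiH (8 equiv), TFA (1.5 equiv), CH2Cl2, −20 to 0 °C; Et3N quench
Reagents that add atoms: none
Why: Ionic hydrogenation: the carbinol flanked by four ortho alkoxy groups ionises with a small amount of TFA at low temperature and is reduced by hydride transfer from Et3SiH, under conditions too mild and short to cleave aryl MOM ethers.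

Step 7
Reactants: 9 2-{[3-bromo-2-methoxy-4,6-bis(methoxymethoxy)phenyl]methyl}-5-methoxy-1,3-bis(methoxymethoxy)benzene
Product: 10 1-bromo-3-{[3-bromo-2-methoxy-4,6-bis(methoxymethoxy)phenyl]methyl}-6-methoxy-2,4-bis(methoxymethoxy)benzene
Conditions: NBS (1.0 equiv), MeCN, −20 to 0 °C, dark
Reagents that add atoms: N-bromosuccinimide, O=C1CCC(=O)N1Br
Why: Electrophilic aromatic bromination with one equivalent of NBS should go to ring A, whose two open positions are equivalent by symmetry (each between OMe and OMOM), because the only open position of ring B is meta to bromine and shielded by two MOM ethers, so a single dibromide should result.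

Step 8
Reactants: 11 (R)-3-chloro-1-phenylpropan-1-ol
Product: 12 (R)-2-phenyloxetane
Conditions: KOt-Bu (1.2 equiv), THF, 0 °C to rt
Reagents that add atoms: none
Why: Deprotonation and intramolecular Williamson etherification (4-exo-tet) closes the oxetane at the primary chloride without touching the carbinol stereocentre, so the (R) configuration of 11 is kept.

Step 9
Reactants: 10 1-bromo-3-{[3-bromo-2-methoxy-4,6-bis(methoxymethoxy)phenyl]methyl}-6-methoxy-2,4-bis(methoxymethoxy)benzene; 12 (R)-2-phenyloxetane (two molecules are incorporated, one at each aryllithium site)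
Product: 14 (1R)-3-[3-({3-[(3R)-3-hydroxy-3-phenylpropyl]-2-methoxy-4,6-bis(methoxymethoxy)phenyl}methyl)-6-methoxy-2,4-bis(methoxymethoxy)phenyl]-1-phenylpropan-1-ol, via dilithio arene 13 (not isolated)
Conditions: t-BuLi (4.2 equiv), THF, −78 °C, 30 min; then 12 (3 equiv, of which two are incorporated), then BF3·OEt2 (3 equiv) dropwise, −78 °C, 2 h; aqueous quench
Reagents that add atoms: (R)-2-phenyloxetane (second equivalent of 12), C1C[C@H](c2ccccc2)O1
Why: Twofold bromine–lithium exchange gives dilithio arene 13, each C–Li flanked by OMe and OMOM, and each of the two aryl carbanions then attacks one molecule of BF3-complexed oxetane 12 from the backside at the unsubstituted CH2–O carbon, so that two molecules of 12 are taken up, both C4a–C4 bonds form and the ring strain is released. The closest known reaction is the BF3·OEt2-promoted opening of oxetanes by alkyl- and aryllithiums at −78 °C. No ring is closed in this step. No stereocentre is created: the C2–O bond of each oxetane is not touched, so both carbinol centres keep the (R) configuration bought with 11 (same priority order O > Ph > CH2 > H). The step needs attack at CH2 and not at the benzylic C–O carbon; the di-ortho-substituted aryllithium is too hindered for the secondary benzylic carbon, and at −78 °C an unsubstituted phenyl does not support ionisation of the benzylic C–O bond, so the SN2 path at the primary carbon should prevail. Excess oxetane and BF3·OEt2 are used so that both sites react before arylborate formation consumes the nucleophile.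

Step 10
Reactants: 14 (1R)-3-[3-({3-[(3R)-3-hydroxy-3-phenylpropyl]-2-methoxy-4,6-bis(methoxymethoxy)phenyl}methyl)-6-methoxy-2,4-bis(methoxymethoxy)phenyl]-1-phenylpropan-1-ol
Product: 15 4-[(3R)-3-hydroxy-3-phenylpropyl]-2-({4,6-dihydroxy-3-[(3R)-3-hydroxy-3-phenylpropyl]-2-methoxyphenyl}methyl)-5-methoxybenzene-1,3-diol
Conditions: HCl (3 M aq), MeOH–THF, 40 °C, under argon
Reagents that add atoms: none
Why: Acid-catalysed acetal exchange with methanol removes the four aryl MOM ethers, while the secondary benzylic alcohols next to an unsubstituted phenyl ring do not ionise in dilute acid at this temperature, so the (R) centres are kept.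

Step 11
Reactants: 15 4-[(3R)-3-hydroxy-3-phenylpropyl]-2-({4,6-dihydroxy-3-[(3R)-3-hydroxy-3-phenylpropyl]-2-methoxyphenyl}methyl)-5-methoxybenzene-1,3-diol
Product: 16 (2S)-8-{[(2S)-7-hydroxy-5-methoxy-2-phenyl-3,4-dihydro-2H-chromen-6-yl]methyl}-5-methoxy-2-phenyl-3,4-dihydro-2H-chromen-7-ol (CNP0178097.1)
Conditions: PPh3 (3 equiv), DIAD (3 equiv, slow addition), THF (0.01 M), 0 °C to rt
Reagents that add atoms: none
Why: Twofold intramolecular Mitsunobu etherification: each carbinol activated by PPh3–DIAD is displaced in a 6-exo-tet SN2 reaction by the only phenol ortho to its chain (O-8a; the other ortho position carries OMe and the free 7-OH is para), so both pyran rings close with inversion, (R) to (S), and high dilution suppresses intermolecular etherification by the 7-hydroxyls.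

**Compound list**

1 | 5-methoxyresorcinol | COc1cc(O)cc(O)c1 | starting material
2 | 1-methoxy-3,5-bis(methoxymethoxy)benzene | COCOc1cc(OC)cc(OCOC)c1 | intermediate
3 | 2,4,6-trihydroxybenzaldehyde | O=Cc1c(O)cc(O)cc1O | starting material
4 | 2-hydroxy-4,6-bis(methoxymethoxy)benzaldehyde | COCOc1cc(O)c(C=O)c(OCOC)c1 | intermediate
5 | 3-bromo-2-hydroxy-4,6-bis(methoxymethoxy)benzaldehyde | COCOc1cc(OCOC)c(Br)c(O)c1C=O | intermediate
6 | 3-bromo-2-methoxy-4,6-bis(methoxymethoxy)benzaldehyde | COCOc1cc(OCOC)c(Br)c(OC)c1C=O | intermediate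
7 | [4-methoxy-2,6-bis(methoxymethoxy)phenyl]lithium (ring A aryllithium) | [Li]c1c(OCOC)cc(OC)cc1OCOC | intermediate
8 | [3-bromo-2-methoxy-4,6-bis(methoxymethoxy)phenyl][4-methoxy-2,6-bis(methoxymethoxy)phenyl]methanol (racemic) | COCOc1cc(OC)cc(OCOC)c1C(O)c1c(OC)c(Br)c(OCOC)cc1OCOC | intermediate
9 | 2-{[3-bromo-2-methoxy-4,6-bis(methoxymethoxy)phenyl]methyl}-5-methoxy-1,3-bis(methoxymethoxy)benzene | COCOc1cc(OC)cc(OCOC)c1Cc1c(OC)c(Br)c(OCOC)cc1OCOC | intermediate
10 | 1-bromo-3-{[3-bromo-2-methoxy-4,6-bis(methoxymethoxy)phenyl]methyl}-6-methoxy-2,4-bis(methoxymethoxy)benzene | COCOc1cc(OC)c(Br)c(OCOC)c1Cc1c(OC)c(Br)c(OCOC)cc1OCOC | intermediate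
11 | (R)-3-chloro-1-phenylpropan-1-ol | ClCC[C@H](c1ccccc1)O | starting material
12 | (R)-2-phenyloxetane | C1C[C@H](c2ccccc2)O1 | intermediate
13 | dilithio arene (10 with lithium in place of both bromines) | COCOc1cc(OC)c([Li])c(OCOC)c1Cc1c(OC)c([Li])c(OCOC)cc1OCOC | intermediate
14 | (1R)-3-[3-({3-[(3R)-3-hydroxy-3-phenylpropyl]-2-methoxy-4,6-bis(methoxymethoxy)phenyl}methyl)-6-methoxy-2,4-bis(methoxymethoxy)phenyl]-1-phenylpropan-1-ol | COCOc1cc(OC)c(CC[C@H](c2ccccc2)O)c(OCOC)c1Cc1c(OC)c(CC[C@H](c2ccccc2)O)c(OCOC)cc1OCOC | intermediate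
15 | 4-[(3R)-3-hydroxy-3-phenylpropyl]-2-({4,6-dihydroxy-3-[(3R)-3-hydroxy-3-phenylpropyl]-2-methoxyphenyl}methyl)-5-methoxybenzene-1,3-diol | Oc1cc(OC)c(CC[C@H](c2ccccc2)O)c(O)c1Cc1c(OC)c(CC[C@H](c2ccccc2)O)c(O)cc1O | intermediate
16 | (2S)-8-{[(2S)-7-hydroxy-5-methoxy-2-phenyl-3,4-dihydro-2H-chromen-6-yl]methyl}-5-methoxy-2-phenyl-3,4-dihydro-2H-chromen-7-ol | COc1cc(O)c(Cc2c(O)cc3c(c2OC)CC[C@@H](c2ccccc2)O3)c2c1CC[C@@H](c1ccccc1)O2 | target

**Step count and risks**

Total step count: 11. Longest linear sequence: 9 steps (steps 2, 3, 4, 5, 6, 7, 9, 10, 11, from 2,4,6-trihydroxybenzaldehyde).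

Steps most likely to fail:

Step 9 (key step). What may go wrong: opening of the BF3-activated oxetane at its benzylic C–O bond, or its ionisation and oligomerisation; capture of the aryllithium by BF3 as an arylborate; a stalled second alkylation that leaves mono-alkylated material. The fallback is a palladium-catalysed alkyl–aryl Negishi coupling, which makes the same C4a–C4 bonds without a Lewis acid. It sets out from 11 and 10 and comes back at 14. Silylation of 11 (TBSCl, imidazole, DMF) should give tert-butyl[(1R)-3-chloro-1-phenylpropoxy]dimethylsilane F1. Finkelstein exchange (NaI, acetone, reflux) should give tert-butyl[(1R)-3-iodo-1-phenylpropoxy]dimethylsilane F2. Zinc insertion (Zn dust, LiCl, THF, 40 °C) should give [(3R)-3-(tert-butyldimethylsilyloxy)-3-phenylpropyl]zinc iodide F3. Coupling of F3 (3 equiv, two of which are incorporated) with 10 (Pd(OAc)2, SPhos, THF–NMP, 60 °C) should give the bis-TBS ether of 14 F4. TBAF in THF then returns 14. The stereocentre is never a reacting centre, so (R) is kept.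

Step 11. What may go wrong: the two free 7-hydroxyls, which cannot cyclise, may capture activated carbinols of other molecules, so oligomer formation competes with the second ring closure. The fallback ties the two 7-oxygens together with a silicon tether before the key step, so that no spectator phenol is free during ring closure. It sets out from 10 and comes back at 16. HCl in MeOH removes the four MOM groups of 10 and should give 4-bromo-2-[(3-bromo-4,6-dihydroxy-2-methoxyphenyl)methyl]-5-methoxybenzene-1,3-diol F5. t-Bu2Si(OTf)2 with 2,6-lutidine at high dilution should bridge the two less hindered hydroxyls ortho to the methylene (on ring A the one not flanked by bromine), giving the eight-membered cyclic di-tert-butylsilylene of F5 F6. MOMCl and i-Pr2NEt in CH2Cl2 cap the two remaining 8a-hydroxyls to give the bis-MOM ether of F6 F7. The conditions of step 9 should give the silylene-tethered (R,R)-diol F8. HCl in MeOH at rt, which the hindered silylene should survive, should give the silylene-tethered diphenol diol F9. The conditions of step 11 should then close both rings to the silylene-tethered bis-(2S)-flavan F10, and HF·pyridine in THF releases 16.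

Step 6. What may go wrong: partial loss of MOM ethers under TFA, giving a mixture of partly deprotected diarylmethanes. The fallback is deliberate global cleavage followed by re-protection. It sets out from 8 and comes back at 9. Et3SiH with excess TFA in CH2Cl2 at rt, followed by HCl in MeOH, should give 2-[(3-bromo-4,6-dihydroxy-2-methoxyphenyl)methyl]-5-methoxybenzene-1,3-diol F11. MOMCl and NaH in DMF then return 9.

**Further compounds**

F1 | step 9 | tert-butyl[(1R)-3-chloro-1-phenylpropoxy]dimethylsilane | ClCC[C@H](c1ccccc1)O[Si](C)(C)C(C)(C)C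
F2 | step 9 | tert-butyl[(1R)-3-iodo-1-phenylpropoxy]dimethylsilane | ICC[C@H](c1ccccc1)O[Si](C)(C)C(C)(C)C
F3 | step 9 | [(3R)-3-(tert-butyldimethylsilyloxy)-3-phenylpropyl]zinc iodide | I[Zn]CC[C@H](c1ccccc1)O[Si](C)(C)C(C)(C)C
F4 | step 9 | bis-TBS ether of 14 | COCOc1cc(OC)c(CC[C@H](c2ccccc2)O[Si](C)(C)C(C)(C)C)c(OCOC)c1Cc1c(OC)c(CC[C@H](c2ccccc2)O[Si](C)(C)C(C)(C)C)c(OCOC)cc1OCOC
F5 | step 11 | 4-bromo-2-[(3-bromo-4,6-dihydroxy-2-methoxyphenyl)methyl]-5-methoxybenzene-1,3-diol | Oc1cc(OC)c(Br)c(O)c1Cc1c(OC)c(Br)c(O)cc1O
F6 | step 11 | cyclic di-tert-butylsilylene of F5 (silicon on ring A O-7 and ring B O-7; 12H-dibenzo[d,g][1,3,2]dioxasilocin core) | CC(C)(C)[Si]1(C(C)(C)C)Oc2cc(OC)c(Br)c(O)c2Cc2c(OC)c(Br)c(O)cc2O1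
F7 | step 11 | bis-MOM ether of F6 | CC(C)(C)[Si]1(C(C)(C)C)Oc2cc(OC)c(Br)c(OCOC)c2Cc2c(OC)c(Br)c(OCOC)cc2O1
F8 | step 11 | silylene-tethered (R,R)-diol | CC(C)(C)[Si]1(C(C)(C)C)Oc2cc(OC)c(CC[C@H](c3ccccc3)O)c(OCOC)c2Cc2c(OC)c(CC[C@H](c3ccccc3)O)c(OCOC)cc2O1
F9 | step 11 | silylene-tethered diphenol diol | CC(C)(C)[Si]1(C(C)(C)C)Oc2cc(OC)c(CC[C@H](c3ccccc3)O)c(O)c2Cc2c(OC)c(CC[C@H](c3ccccc3)O)c(O)cc2O1
F10 | step 11 | silylene-tethered bis-(2S)-flavan | CC(C)(C)[Si]1(C(C)(C)C)Oc2cc(OC)c3c(c2Cc2c(OC)c4c(cc2O1)O[C@H](c2ccccc2)CC4)O[C@H](c2ccccc2)CC3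
F11 | step 6 | 2-[(3-bromo-4,6-dihydroxy-2-methoxyphenyl)methyl]-5-methoxybenzene-1,3-diol | Oc1cc(OC)cc(O)c1Cc1c(OC)c(Br)c(O)cc1O
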